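(Readings and results are simulated on assumed constants, noise included.)

Time first: red gets 8.0 d, violet 25 d, and you can bracket by hand how far each climbs in that time.

| setting | larch | elm | violet | red |
|---|---|---|---|---|
| substrate | 0.30 M | 0.30 M | 0.30 M | 0.30 M |
| fresh partner | 0.28 equiv | 0.73 equiv | 0.450 equiv | 0.900 equiv |
| gas | 15 mM (held) | 15 mM (held) | 15 mM (held) | 15 mM (held) |
| remark | run made earlier | run made earlier |  |  |
| time |  |  | 25 d | 8.0 d |

- larch (time / d: target / %, substrate / %): 0.417: 1.8, 91.7; 0.625: 2.5, 85.3; 1.04: 5.1, 72.7; 1.67: 7.5, 48.8; 2.50: 17.2, 23.0; 4.00: 24.6, 2.8; 6.00: 27.6, 0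
- elm (time / d: target / %, substrate / %): 0.417: 0.3, 96.3; 0.625: 0.5, 92.9; 1.04: 1.3, 86.8; 1.67: 10.5, 71.3; 2.50: 26.1, 40.9; 4.00: 51.5, 9.5; 6.00: 62.9, 2.3

(each reading ± 1 percentage point)

- at the start none of coupling partner is dissolved
- reactions considered so far: gas <-> coupling partner; open intermediate + second intermediate -> target; substrate + coupling partner -> open intermediate; coupling partner + fresh partner -> second intermediate

- the flask that ends with the higher amount of target, in percent of the substrate charged, or "neither" when 2 percentage points or less lies between them (violet / red / neither)
- final target, as a percentage of the substrate charged, in violet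
- final target, as a percentage of the substrate charged, in red

1. Upper bound. One target takes one second intermediate, which takes one fresh partner, so fresh partner is the limiting reagent while its charge lies below the substrate's. The larch run agrees: 27.6% from 0.28 equiv. Call the charge c, as a fraction of the substrate.

2. Compute only the correction: the shortfall S, which is c minus target. Let a be the substrate's surplus over c. Once substrate and fresh partner are consumed, second intermediate is S and open intermediate is a + S. So dS/dt = −κS(a + S), and S/(a + S) falls as exp(−κat).

3. Read κ from the elm run. Its S falls from 47 percentage points at 2.50 d to 10 points at 6.00 d, while open intermediate averages 35.6%. That gives the coupling constant κ, the fractional fall of S per day per unit of open intermediate: 1.23 d⁻¹, a reading.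

4. Tighten red from above. Start the clock at zero, as if both intermediates stood ready: with a = 10.0%, target reaches 84.9%.

5. Tighten red from below. By 4.00 d the elm run had consumed substrate and fresh partner at 0.409 d⁻¹, taking its fresh partner as consumed. At that pace red needs 4.65 d. Start the clock there instead: 75.3%.

6. My reckoning: red near the middle, 80.1%. Violet's lower bound, reckoned the same way, is 45.0%, its ceiling, so red is higher.

The forecast says red, with 44.5% (42% to 46%) for violet and 75% (67% to 82%) for red, where “Its intermediates then couple slowly”, and its red value stands just under my lower bound.

The flasks give 45.0% in violet and 80.7% in red, so red ends higher, inside my bracket.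

    gas ⇌ coupling partner, rate k1*(csat - [coupling partner]) (kL = 0.580 h⁻¹)
    open intermediate + second intermediate → target (k = 0.180 M⁻¹ h⁻¹)
    substrate + coupling partner → open intermediate (k = 4.20 M⁻¹ h⁻¹)
    coupling partner + fresh partner → second intermediate (k = 41.0 M⁻¹ h⁻¹)

Red has not come to rest at 8.0 d: S is still 9.3 points. Near rest S decays pseudo-first-order, halving every ln(2)/κa; this is an estimate from the scattered elm reading of κ, and it comes to about 5.62 d for red and about 1.02 d for violet. Violet holds 45.0% target at 12.5 d and 45.0% at 250 d. Carrying red's S forward with the κ read from the elm run to 80.0 d gives an estimated <0.001%. There the flask stands at 90.0% target and 10.0% open intermediate.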